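Everything rests on cutting the O1–C2 bond of the dihydrobenzofuran. C2 is benzylic and para to the phenol oxygen of the guaiacyl ring on C2 (ring C), so it can pass through a ring C para-quinone methide, while the diol wing must keep the same atoms open. In one operation, buffered fluoride frees the phenols, the ring C phenoxide expels a benzylic acetate, the phenoxide of the fused arene (ring A) closes the five-membered ring trans to C3, and every silyl ether falls, giving the target. The precursor is the open (3R,4R)-dibenzylbutyrolactone with seven TBS ethers and one benzylic acetate, made by lactone alkylation from a syn-aldol-derived bromide and an anti-aldol-derived lactone.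

Key step: step 23

Ring letters: A, fused arene of the dihydrobenzofuran; B, arene carrying the diol wing; C, guaiacyl ring on C2; D, guaiacyl ring of the diol wing. TBS = tert-butyldimethylsilyl, TES = triethylsilyl.

Assumption on the chemistry: the acetate carbon of the precursor is carried as the single (S) epimer that the syn-aldol delivers. This carbon becomes planar in the key step, so the choice only removes a diastereomer mixture from the late intermediates.

Both wings come from one arylacetyl imide (9) and one aldehyde (11). No configurationally labile α-aryl aldehyde is used.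

**Common aryl unit**

Step 1
Reactants: 1 5-iodovanillin
Product: 2 4-(TBS-oxy)-3-iodo-5-methoxybenzaldehyde
Conditions: TBSCl, imidazole, DMF, rt
Reagents that add atoms: tert-butyldimethylsilyl chloride, CC(C)(C)[Si](C)(C)Cl
Why: Imidazole-promoted silyl ether formation puts the fluoride-labile group on the phenol that later serves as the ring A or ring B phenoxide.

Step 2
Reactants: 2 4-(TBS-oxy)-3-iodo-5-methoxybenzaldehyde
Product: 3 [4-(TBS-oxy)-3-iodo-5-methoxyphenyl]methanol
Conditions: NaBH4, THF/MeOH, 0 °C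
Reagents that add atoms: none
Why: Borohydride reduction of the aldehyde removes the electrophilic carbonyl before any enolate chemistry and gives the carbon that later becomes the benzylic bromide.

Step 3
Reactants: 3 [4-(TBS-oxy)-3-iodo-5-methoxyphenyl]methanol
Product: 4 aryl iodide bearing the TBS-protected phenol and the TES-protected benzylic alcohol
Conditions: TESCl, imidazole, CH2Cl2, 0 °C
Reagents that add atoms: triethylsilyl chloride, CC[Si](CC)(CC)Cl
Why: Silyl ether formation with a triethylsilyl group, which mild acid cleaves much faster than a TBS ether, so this one oxygen can be unmasked alone later.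

Step 4
Reactants: 4 aryl iodide bearing the TBS-protected phenol and the TES-protected benzylic alcohol
Product: 5 benzyl arylacetate
Conditions: BrZnCH2CO2Bn (from benzyl bromoacetate, Zn dust, THF), Pd2(dba)3 (cat.), XPhos (cat.), THF, 60 °C
Reagents that add atoms: benzyl bromoacetate, O=C(CBr)OCc1ccccc1
Why: Negishi-type cross-coupling of a Reformatsky reagent (palladium-catalysed arylation of a zinc ester enolate) joins the acetate carbon to the iodide-bearing ring carbon under neutral conditions that spare both silyl ethers.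

Step 5
Reactants: 5 benzyl arylacetate
Product: 6 arylacetic acid
Conditions: H2 (1 atm), Pd/C, EtOAc, rt
Reagents that add atoms: none
Why: Hydrogenolysis of the benzyl ester frees the acid without base or strong acid, so the aryl TBS ether and the TES ether should be untouched.

Step 6
Reactants: 6 arylacetic acid; 7 (S)-4-benzyl-2-oxazolidinone
Product: 9 (4S)-4-benzyl-3-(arylacetyl)oxazolidin-2-one, via mixed pivalic anhydride 8 (not isolated)
Conditions: PivCl, Et3N, THF, −20 °C; then 7, LiCl, −20 °C → rt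
Reagents that add atoms: none
Why: N-acylation of the oxazolidinone through the mixed pivalic anhydride with LiCl activation is the standard mild attachment of an Evans auxiliary and needs no strong base.

Step 7
Reactants: 10 vanillin
Product: 11 4-(TBS-oxy)-3-methoxybenzaldehyde
Conditions: TBSCl, imidazole, DMF, rt
Reagents that add atoms: tert-butyldimethylsilyl chloride, CC(C)(C)[Si](C)(C)Cl
Why: Silyl ether formation gives the aldehyde partner for both aldol reactions with its phenol masked as the later fluoride trigger.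

**Acetate-wing bromide (ring A and ring C)**

Step 8
Reactants: 9 (4S)-4-benzyl-3-(arylacetyl)oxazolidin-2-one; 11 4-(TBS-oxy)-3-methoxybenzaldehyde
Product: 13 (2S,3S) syn-aldol adduct, via Z dibutylboron enolate 12 (not isolated)
Conditions: Bu2BOTf, i-Pr2NEt, CH2Cl2, −78 → 0 °C; then 11, −78 → 0 °C; pH 7 buffer, MeOH, H2O2, 0 °C
Reagents that add atoms: none
Why: Evans syn-aldol reaction, in which the Z boron enolate reacts through a Zimmerman–Traxler chair on the face away from the auxiliary benzyl group and so sets C2 (S, the future C3 of the dihydrofuran) and the carbinol C3 (S) of the acyl chain.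

Step 9
Reactants: 13 (2S,3S) syn-aldol adduct
Product: 14 (1S,2R)-1-(ring C)-2-(ring A)-propane-1,3-diol
Conditions: LiBH4, MeOH (1 equiv), THF, 0 °C
Reagents that add atoms: none
Why: Reductive cleavage of the imide by hydride attack at the exocyclic carbonyl gives the 1,3-diol and releases the auxiliary without touching either stereocentre.

Step 10
Reactants: 14 (1S,2R)-1-(ring C)-2-(ring A)-propane-1,3-diol
Product: 15 (1S,2R) secondary alcohol with the primary TBS ether
Conditions: TBSCl (1.1 equiv), imidazole, CH2Cl2, 0 °C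
Reagents that add atoms: tert-butyldimethylsilyl chloride, CC(C)(C)[Si](C)(C)Cl
Why: Selective silylation of the primary hydroxyl, because the secondary benzylic hydroxyl sits between two aryl-bearing carbons and reacts far more slowly.

Step 11
Reactants: 15 (1S,2R) secondary alcohol with the primary TBS ether
Product: 16 (1S,2R) benzylic acetate
Conditions: Ac2O, Et3N, DMAP (cat.), CH2Cl2, 0 °C → rt
Reagents that add atoms: acetic anhydride, CC(=O)OC(C)=O
Why: DMAP-catalysed acetylation (nucleophilic acyl-transfer catalysis) turns the benzylic hydroxyl into the leaving group that the quinone methide formation needs.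

Step 12
Reactants: 16 (1S,2R) benzylic acetate
Product: 17 ring A benzylic alcohol
Conditions: PPTS (cat.), MeOH/CH2Cl2, 0 °C
Reagents that add atoms: none
Why: Acid-catalysed methanolysis removes the primary TES ether selectively, since TBS ethers and the acetate react far more slowly with PPTS at 0 °C.

Step 13
Reactants: 17 ring A benzylic alcohol
Product: 18 ring A benzylic bromide
Conditions: CBr4, PPh3, CH2Cl2, 0 °C
Reagents that add atoms: carbon tetrabromide, BrC(Br)(Br)Br
Why: The Appel reaction converts the benzylic alcohol into the bromide under neutral conditions that spare the acetate and the silyl ethers.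

**Diol-wing lactone (ring B and ring D)**

Step 14
Reactants: 9 (4S)-4-benzyl-3-(arylacetyl)oxazolidin-2-one; 11 4-(TBS-oxy)-3-methoxybenzaldehyde
Product: 20 (2R,3S) anti-aldol adduct, via trimethylsilyl ether 19 (not isolated)
Conditions: MgCl2 (20 mol%), Et3N, TMSCl, EtOAc, rt; then citric acid, MeOH, 0 °C
Reagents that add atoms: none
Why: Magnesium-halide-catalysed direct anti-aldol reaction of an N-acyloxazolidinone with an aromatic aldehyde (soft enolisation with silyl trapping), in which the chelated magnesium Z enolate reacts through a boat transition state on the face away from the auxiliary benzyl group and so sets C2 (R) and C3 (S) of the acyl chain, the anti pattern of the diol wing.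

Step 15
Reactants: 20 (2R,3S) anti-aldol adduct
Product: 21 (1S,2S)-1-(ring D)-2-(ring B)-propane-1,3-diol
Conditions: LiBH4, MeOH (1 equiv), THF, 0 °C
Reagents that add atoms: none
Why: Reductive cleavage of the imide by hydride attack at the exocyclic carbonyl gives the diol with both stereocentres of the wing in their final configuration.

Step 16
Reactants: 21 (1S,2S)-1-(ring D)-2-(ring B)-propane-1,3-diol
Product: 22 (1S,2S) bis-TBS ether
Conditions: TBSOTf, 2,6-lutidine, CH2Cl2, −78 → 0 °C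
Reagents that add atoms: tert-butyldimethylsilyl triflate, CC(C)(C)[Si](C)(C)OS(=O)(=O)C(F)(F)F
Why: Silylation with the silyl triflate and a hindered base protects the primary and the hindered secondary hydroxyl in one operation, and the benzylic oxygen becomes a silyl ether that cannot act as a leaving group later.

Step 17
Reactants: 22 (1S,2S) bis-TBS ether
Product: 23 ring B benzylic alcohol
Conditions: PPTS (cat.), MeOH/CH2Cl2, 0 °C
Reagents that add atoms: none
Why: Acid-catalysed methanolysis removes only the primary TES ether, because the four TBS ethers react much more slowly under these conditions.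

Step 18
Reactants: 23 ring B benzylic alcohol
Product: 24 ring B benzylic bromide
Conditions: CBr4, PPh3, CH2Cl2, 0 °C
Reagents that add atoms: carbon tetrabromide, BrC(Br)(Br)Br
Why: The Appel reaction gives the benzylic bromide under neutral conditions compatible with all silyl ethers.

Step 19
Reactants: 25 (R)-4-benzyl-2-oxazolidinone
Product: 27 methyl 4-[(4R)-4-benzyl-2-oxooxazolidin-3-yl]-4-oxobutanoate, via N-lithio oxazolidinone 26 (not isolated)
Conditions: n-BuLi, THF, −78 °C; then methyl 4-chloro-4-oxobutanoate, −78 → 0 °C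
Reagents that add atoms: methyl 4-chloro-4-oxobutanoate, COC(=O)CCC(Cl)=O
Why: N-acylation of the lithiated oxazolidinone with an acid chloride gives the succinate half-imide that carries all four lactone carbons.

Step 20
Reactants: 27 methyl 4-[(4R)-4-benzyl-2-oxooxazolidin-3-yl]-4-oxobutanoate; 24 ring B benzylic bromide
Product: 29 (3R)-benzylated succinyl imide, via sodium Z enolate 28 (not isolated)
Conditions: NaHMDS, THF, −78 °C; then 24, −78 → −30 °C
Reagents that add atoms: none
Why: Evans asymmetric alkylation, in which the chelated sodium Z enolate forms at the more acidic imide α-carbon and is benzylated on the face away from the auxiliary benzyl group, setting the future lactone C4 as R.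

Step 21
Reactants: 29 (3R)-benzylated succinyl imide
Product: 31 (4R)-4-(ring B benzyl)dihydrofuran-2(3H)-one, via hydroxy ester 30 (not isolated)
Conditions: NaBH4, THF/H2O, 0 °C → rt; then PPTS (cat.), CH2Cl2, rt
Reagents that add atoms: none
Why: Borohydride reduction of the N-acyloxazolidinone in aqueous THF leaves the methyl ester alone, and the resulting γ-hydroxy ester lactonises by intramolecular transesterification without strong acid or base.

**Union and key step**

Step 22
Reactants: 31 (4R)-4-(ring B benzyl)dihydrofuran-2(3H)-one; 18 ring A benzylic bromide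
Product: 33 heptasilylated seco lactone with the benzylic acetate, via lithium lactone enolate 32 (not isolated)
Conditions: LiHMDS, THF, −78 °C; then 18, DMPU, −78 → −40 °C
Reagents that add atoms: none
Why: Alkylation of the lithium lactone enolate occurs anti to the C4 substituent (1,2-induction in the five-membered enolate) and sets C3 as R in the trans lactone, while the benzylic bromide should react at −78 °C much faster than the hindered secondary acetate.

Step 23
Reactants: 33 heptasilylated seco lactone with the benzylic acetate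
Product: 35 target CNP0199264.2, via ring C quinone methide 34 (not isolated)
Conditions: TBAF, AcOH (1:1), THF, 0 °C → rt
Reagents that add atoms: none
Why: Fluoride cleaves the four aryl silyl ethers first, the ring C phenoxide expels acetate by 1,6-elimination to give a para-quinone methide whose exocyclic carbon is the future C2, the neighbouring ring A phenoxide adds to that carbon and re-aromatises ring C, and the three alkyl silyl ethers are then cleaved in the same pot. The closest known reaction type is the fluoride- or base-triggered formation of para-quinone methides from para-silyloxybenzyl esters with intramolecular phenol capture, the laboratory counterpart of phenylcoumaran formation. The dihydrofuran ring closes in the 5-exo-trig mode and forms the O1–C2 bond. C2 is controlled by the fixed C3 stereocentre, because in the cyclisation transition state the guaiacyl group turns away from the C3 silyloxymethyl group, giving the 2,3-trans (2S,3R) ring, which is also the more stable isomer. The step needs trans selectivity and reaction at the acetate wing only, and the second is secured because only this wing has a carboxylate leaving group: the diol wing carries a silyl ether and then a hydroxyl at its benzylic carbon, neither of which a phenoxide expels at room temperature, and the acetate buffer keeps out acid that could ionise that carbinol. Because the acetate carbon becomes planar, its configuration in 33 does not matter.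

**Compound list**

1 | 5-iodovanillin (4-hydroxy-3-iodo-5-methoxybenzaldehyde) | COc1cc(C=O)cc(I)c1O | starting material
2 | 4-(tert-butyldimethylsilyloxy)-3-iodo-5-methoxybenzaldehyde | COc1cc(C=O)cc(I)c1O[Si](C)(C)C(C)(C)C | intermediate
3 | [4-(tert-butyldimethylsilyloxy)-3-iodo-5-methoxyphenyl]methanol | COc1cc(CO)cc(I)c1O[Si](C)(C)C(C)(C)C | intermediate
4 | tert-butyl{2-iodo-6-methoxy-4-[(triethylsilyloxy)methyl]phenoxy}dimethylsilane | COc1cc(CO[Si](CC)(CC)CC)cc(I)c1O[Si](C)(C)C(C)(C)C | intermediate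
5 | benzyl 2-{2-(TBS-oxy)-3-methoxy-5-[(triethylsilyloxy)methyl]phenyl}acetate | COc1cc(CO[Si](CC)(CC)CC)cc(CC(=O)OCc2ccccc2)c1O[Si](C)(C)C(C)(C)C | intermediate
6 | 2-{2-(TBS-oxy)-3-methoxy-5-[(triethylsilyloxy)methyl]phenyl}acetic acid | COc1cc(CO[Si](CC)(CC)CC)cc(CC(=O)O)c1O[Si](C)(C)C(C)(C)C | intermediate
7 | (S)-4-benzyl-2-oxazolidinone | O=C1OC[C@H](Cc2ccccc2)N1 | starting material
8 | mixed anhydride of acid 6 with pivalic acid | COc1cc(CO[Si](CC)(CC)CC)cc(CC(=O)OC(=O)C(C)(C)C)c1O[Si](C)(C)C(C)(C)C | intermediate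
9 | (4S)-4-benzyl-3-(2-{2-(TBS-oxy)-3-methoxy-5-[(triethylsilyloxy)methyl]phenyl}acetyl)oxazolidin-2-one | COc1cc(CO[Si](CC)(CC)CC)cc(CC(=O)N2C(=O)OC[C@@H]2Cc2ccccc2)c1O[Si](C)(C)C(C)(C)C | intermediate
10 | vanillin | COc1cc(C=O)ccc1O | starting material
11 | 4-(tert-butyldimethylsilyloxy)-3-methoxybenzaldehyde | COc1cc(C=O)ccc1O[Si](C)(C)C(C)(C)C | intermediate
12 | (Z)-dibutylboron enolate of imide 9 | CCCCB(CCCC)O/C(N1C(=O)OC[C@@H]1Cc1ccccc1)=C\c1cc(CO[Si](CC)(CC)CC)cc(OC)c1O[Si](C)(C)C(C)(C)C | intermediate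
13 | (4S)-4-benzyl-3-[(2S,3S)-3-hydroxy-3-[4-(TBS-oxy)-3-methoxyphenyl]-2-{2-(TBS-oxy)-3-methoxy-5-[(triethylsilyloxy)methyl]phenyl}propanoyl]oxazolidin-2-one | COc1cc(CO[Si](CC)(CC)CC)cc([C@H](C(=O)N2C(=O)OC[C@@H]2Cc2ccccc2)[C@H](O)c2ccc(O[Si](C)(C)C(C)(C)C)c(OC)c2)c1O[Si](C)(C)C(C)(C)C | intermediate
14 | (1S,2R)-1-[4-(TBS-oxy)-3-methoxyphenyl]-2-{2-(TBS-oxy)-3-methoxy-5-[(triethylsilyloxy)methyl]phenyl}propane-1,3-diol | COc1cc(CO[Si](CC)(CC)CC)cc([C@H](CO)[C@H](O)c2ccc(O[Si](C)(C)C(C)(C)C)c(OC)c2)c1O[Si](C)(C)C(C)(C)C | intermediate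
15 | (1S,2R)-3-(TBS-oxy)-1-[4-(TBS-oxy)-3-methoxyphenyl]-2-{2-(TBS-oxy)-3-methoxy-5-[(triethylsilyloxy)methyl]phenyl}propan-1-ol | COc1cc(CO[Si](CC)(CC)CC)cc([C@H](CO[Si](C)(C)C(C)(C)C)[C@H](O)c2ccc(O[Si](C)(C)C(C)(C)C)c(OC)c2)c1O[Si](C)(C)C(C)(C)C | intermediate
16 | (1S,2R)-3-(TBS-oxy)-1-[4-(TBS-oxy)-3-methoxyphenyl]-2-{2-(TBS-oxy)-3-methoxy-5-[(triethylsilyloxy)methyl]phenyl}propyl acetate | COc1cc(CO[Si](CC)(CC)CC)cc([C@H](CO[Si](C)(C)C(C)(C)C)[C@H](OC(C)=O)c2ccc(O[Si](C)(C)C(C)(C)C)c(OC)c2)c1O[Si](C)(C)C(C)(C)C | intermediate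
17 | (1S,2R)-3-(TBS-oxy)-1-[4-(TBS-oxy)-3-methoxyphenyl]-2-[2-(TBS-oxy)-5-(hydroxymethyl)-3-methoxyphenyl]propyl acetate | COc1cc(CO)cc([C@H](CO[Si](C)(C)C(C)(C)C)[C@H](OC(C)=O)c2ccc(O[Si](C)(C)C(C)(C)C)c(OC)c2)c1O[Si](C)(C)C(C)(C)C | intermediate
18 | (1S,2R)-2-[5-(bromomethyl)-2-(TBS-oxy)-3-methoxyphenyl]-3-(TBS-oxy)-1-[4-(TBS-oxy)-3-methoxyphenyl]propyl acetate | COc1cc(CBr)cc([C@H](CO[Si](C)(C)C(C)(C)C)[C@H](OC(C)=O)c2ccc(O[Si](C)(C)C(C)(C)C)c(OC)c2)c1O[Si](C)(C)C(C)(C)C | intermediate
19 | O-trimethylsilyl ether of anti-aldol adduct 20 | COc1cc([C@@H](O[Si](C)(C)C)[C@H](C(=O)N2C(=O)OC[C@@H]2Cc2ccccc2)c2cc(CO[Si](CC)(CC)CC)cc(OC)c2O[Si](C)(C)C(C)(C)C)ccc1O[Si](C)(C)C(C)(C)C | intermediate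
20 | (4S)-4-benzyl-3-[(2R,3S)-3-hydroxy-3-[4-(TBS-oxy)-3-methoxyphenyl]-2-{2-(TBS-oxy)-3-methoxy-5-[(triethylsilyloxy)methyl]phenyl}propanoyl]oxazolidin-2-one | COc1cc([C@@H](O)[C@H](C(=O)N2C(=O)OC[C@@H]2Cc2ccccc2)c2cc(CO[Si](CC)(CC)CC)cc(OC)c2O[Si](C)(C)C(C)(C)C)ccc1O[Si](C)(C)C(C)(C)C | intermediate
21 | (1S,2S)-1-[4-(TBS-oxy)-3-methoxyphenyl]-2-{2-(TBS-oxy)-3-methoxy-5-[(triethylsilyloxy)methyl]phenyl}propane-1,3-diol | COc1cc([C@@H](O)[C@H](CO)c2cc(CO[Si](CC)(CC)CC)cc(OC)c2O[Si](C)(C)C(C)(C)C)ccc1O[Si](C)(C)C(C)(C)C | intermediate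
22 | (1S,2S)-1,3-bis(TBS-oxy)-1-[4-(TBS-oxy)-3-methoxyphenyl]-2-{2-(TBS-oxy)-3-methoxy-5-[(triethylsilyloxy)methyl]phenyl}propane | COc1cc([C@@H](O[Si](C)(C)C(C)(C)C)[C@H](CO[Si](C)(C)C(C)(C)C)c2cc(CO[Si](CC)(CC)CC)cc(OC)c2O[Si](C)(C)C(C)(C)C)ccc1O[Si](C)(C)C(C)(C)C | intermediate
23 | {3-[(1S,2S)-1,3-bis(TBS-oxy)-1-(4-TBS-oxy-3-methoxyphenyl)propan-2-yl]-4-(TBS-oxy)-5-methoxyphenyl}methanol | COc1cc([C@@H](O[Si](C)(C)C(C)(C)C)[C@H](CO[Si](C)(C)C(C)(C)C)c2cc(CO)cc(OC)c2O[Si](C)(C)C(C)(C)C)ccc1O[Si](C)(C)C(C)(C)C | intermediate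
24 | 3-[(1S,2S)-1,3-bis(TBS-oxy)-1-(4-TBS-oxy-3-methoxyphenyl)propan-2-yl]-4-(TBS-oxy)-5-methoxybenzyl bromide | COc1cc([C@@H](O[Si](C)(C)C(C)(C)C)[C@H](CO[Si](C)(C)C(C)(C)C)c2cc(CBr)cc(OC)c2O[Si](C)(C)C(C)(C)C)ccc1O[Si](C)(C)C(C)(C)C | intermediate
25 | (R)-4-benzyl-2-oxazolidinone | O=C1OC[C@@H](Cc2ccccc2)N1 | starting material
26 | N-lithio derivative of 25 | [Li]N1C(=O)OC[C@H]1Cc1ccccc1 | intermediate
27 | methyl 4-[(4R)-4-benzyl-2-oxooxazolidin-3-yl]-4-oxobutanoate | COC(=O)CCC(=O)N1C(=O)OC[C@H]1Cc1ccccc1 | intermediate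
28 | sodium (Z)-enolate of imide 27 | COC(=O)C/C=C(\O[Na])N1C(=O)OC[C@H]1Cc1ccccc1 | intermediate
29 | methyl (3R)-4-[(4R)-4-benzyl-2-oxooxazolidin-3-yl]-4-oxo-3-{3-[(1S,2S)-1,3-bis(TBS-oxy)-1-(4-TBS-oxy-3-methoxyphenyl)propan-2-yl]-4-(TBS-oxy)-5-methoxybenzyl}butanoate | COc1cc([C@@H](O[Si](C)(C)C(C)(C)C)[C@H](CO[Si](C)(C)C(C)(C)C)c2cc(C[C@H](CC(=O)OC)C(=O)N3C(=O)OC[C@H]3Cc3ccccc3)cc(OC)c2O[Si](C)(C)C(C)(C)C)ccc1O[Si](C)(C)C(C)(C)C | intermediate
30 | methyl (3R)-4-hydroxy-3-{3-[(1S,2S)-1,3-bis(TBS-oxy)-1-(4-TBS-oxy-3-methoxyphenyl)propan-2-yl]-4-(TBS-oxy)-5-methoxybenzyl}butanoate | COc1cc([C@@H](O[Si](C)(C)C(C)(C)C)[C@H](CO[Si](C)(C)C(C)(C)C)c2cc(C[C@H](CC(=O)OC)CO)cc(OC)c2O[Si](C)(C)C(C)(C)C)ccc1O[Si](C)(C)C(C)(C)C | intermediate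
31 | (4R)-4-{3-[(1S,2S)-1,3-bis(TBS-oxy)-1-(4-TBS-oxy-3-methoxyphenyl)propan-2-yl]-4-(TBS-oxy)-5-methoxybenzyl}dihydrofuran-2(3H)-one | COc1cc([C@@H](O[Si](C)(C)C(C)(C)C)[C@H](CO[Si](C)(C)C(C)(C)C)c2cc(C[C@H]3COC(=O)C3)cc(OC)c2O[Si](C)(C)C(C)(C)C)ccc1O[Si](C)(C)C(C)(C)C | intermediate
32 | lithium enolate of lactone 31 | COc1cc([C@@H](O[Si](C)(C)C(C)(C)C)[C@H](CO[Si](C)(C)C(C)(C)C)c2cc(C[C@H]3COC(O[Li])=C3)cc(OC)c2O[Si](C)(C)C(C)(C)C)ccc1O[Si](C)(C)C(C)(C)C | intermediate
33 | (3R,4R)-3-{3-[(1S,2R)-1-acetoxy-3-(TBS-oxy)-1-(4-TBS-oxy-3-methoxyphenyl)propan-2-yl]-4-(TBS-oxy)-5-methoxybenzyl}-4-{3-[(1S,2S)-1,3-bis(TBS-oxy)-1-(4-TBS-oxy-3-methoxyphenyl)propan-2-yl]-4-(TBS-oxy)-5-methoxybenzyl}dihydrofuran-2(3H)-one (heptasilylated seco precursor) | COc1cc([C@@H](O[Si](C)(C)C(C)(C)C)[C@H](CO[Si](C)(C)C(C)(C)C)c2cc(C[C@H]3COC(=O)[C@@H]3Cc3cc(OC)c(O[Si](C)(C)C(C)(C)C)c(c3)[C@H](CO[Si](C)(C)C(C)(C)C)[C@H](OC(C)=O)c3ccc(O[Si](C)(C)C(C)(C)C)c(OC)c3)cc(OC)c2O[Si](C)(C)C(C)(C)C)ccc1O[Si](C)(C)C(C)(C)C | intermediate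
34 | ring C para-quinone methide with the four phenols of rings A, B and D and the enone free and the three alkyl TBS ethers still in place | COc1cc([C@@H](O[Si](C)(C)C(C)(C)C)[C@H](CO[Si](C)(C)C(C)(C)C)c2cc(C[C@H]3COC(=O)[C@@H]3Cc3cc(OC)c(O)c(c3)[C@H](CO[Si](C)(C)C(C)(C)C)C=C3C=CC(=O)C(OC)=C3)cc(OC)c2O)ccc1O | intermediate
35 | CNP0199264.2: (3R,4R)-3-{[(2S,3R)-2-(4-hydroxy-3-methoxyphenyl)-3-(hydroxymethyl)-7-methoxy-2,3-dihydro-1-benzofuran-5-yl]methyl}-4-{3-[(1S,2S)-1,3-dihydroxy-1-(4-hydroxy-3-methoxyphenyl)propan-2-yl]-4-hydroxy-5-methoxybenzyl}dihydrofuran-2(3H)-one | COc1cc([C@@H](O)[C@H](CO)c2cc(C[C@H]3COC(=O)[C@@H]3Cc3cc(OC)c4c(c3)[C@H](CO)[C@@H](c3ccc(O)c(OC)c3)O4)cc(OC)c2O)ccc1O | target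

**Step count and risks**

Total step count: 23. Longest linear sequence: 15 steps (steps 1–6, 14–18, 20–23).

The three steps most likely to fail:

1. Step 23 (key step). The quinone methide may be intercepted by water or fluoride before the hindered ring A silyl ether is cleaved. It may also lose the C3 proton to give a stilbene, or close with incomplete trans selectivity. The fallback moves the ring closure to the small fragment, where the diol wing is absent and ring diastereomers can be separated. It sets out from acetate 16. Two equivalents of acetic-acid-buffered TBAF at −20 °C should cleave only the two aryl silyl ethers and give, through the ring C quinone methide F1, the trans-dihydrobenzofuran phenol F2. Re-silylation with TBSCl and imidazole should give the aryl silyl ether F3, PPTS in methanol the benzylic alcohol F4, and the Appel reaction the benzylic bromide F5. Alkylation of lithium enolate 32 with this bromide, as in step 22, should give the hexasilylated cyclised lactone F6. Global desilylation with buffered TBAF returns to the route at target 35.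

2. Step 14. The hindered ortho-silyloxyaryl imide and the electron-rich aldehyde may react slowly or with poor anti or facial selectivity, and the acidic α-aryl position may epimerise. The fallback uses a thiazolidinethione auxiliary, whose magnesium enolate is not chelated and reacts with the opposite facial sense, so the (R)-configured auxiliary is needed. It sets out from acid 6. Coupling with (R)-4-benzylthiazolidine-2-thione (DCC, DMAP) should give the N-acyl thiazolidinethione F7. MgBr2·OEt2 (cat.), Et3N, TMSCl and aldehyde 11 in EtOAc should give the silylated adduct F8 and, after mild acid, the (2R,3S) anti-aldol adduct F9. NaBH4 in THF/EtOH removes the auxiliary and returns to the route at diol 21.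

3. Step 22. The enolate may attack or deprotonate the acetate, the two bulky partners may couple slowly, or the para-silyloxybenzyl bromide may ionise. The fallback replaces the acetate by a tert-butyl carbonate, which has no α-protons and a shielded carbonyl but is an equally good leaving group for the 1,6-elimination. It sets out from alcohol 15. Boc2O and DMAP should give the tert-butyl carbonate F10, PPTS in methanol the benzylic alcohol F11, and the Appel reaction the benzylic bromide F12. Alkylation of enolate 32 should give the carbonate analogue of the precursor F13. Under the conditions of step 23 this compound should lose tert-butyl carbonate, pass through the same quinone methide 34, and return to the route at target 35.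

Further compounds

F1 | step 23 | ring C quinone methide from acetate 16 (both phenols freed, alkyl TBS and TES ethers in place) | COc1cc(CO[Si](CC)(CC)CC)cc([C@H](CO[Si](C)(C)C(C)(C)C)C=C2C=CC(=O)C(OC)=C2)c1O
F2 | step 23 | 4-[(2S,3R)-3-(TBS-oxymethyl)-7-methoxy-5-(triethylsilyloxymethyl)-2,3-dihydro-1-benzofuran-2-yl]-2-methoxyphenol | CC[Si](CC)(CC)OCc1cc(OC)c2c(c1)[C@H](CO[Si](C)(C)C(C)(C)C)[C@@H](c1ccc(O)c(OC)c1)O2
F3 | step 23 | TBS ether of phenol F2 | CC[Si](CC)(CC)OCc1cc(OC)c2c(c1)[C@H](CO[Si](C)(C)C(C)(C)C)[C@@H](c1ccc(O[Si](C)(C)C(C)(C)C)c(OC)c1)O2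
F4 | step 23 | [(2S,3R)-2-(4-TBS-oxy-3-methoxyphenyl)-3-(TBS-oxymethyl)-7-methoxy-2,3-dihydro-1-benzofuran-5-yl]methanol | OCc1cc(OC)c2c(c1)[C@H](CO[Si](C)(C)C(C)(C)C)[C@@H](c1ccc(O[Si](C)(C)C(C)(C)C)c(OC)c1)O2
F5 | step 23 | (2S,3R)-5-(bromomethyl)-2-(4-TBS-oxy-3-methoxyphenyl)-3-(TBS-oxymethyl)-7-methoxy-2,3-dihydro-1-benzofuran | BrCc1cc(OC)c2c(c1)[C@H](CO[Si](C)(C)C(C)(C)C)[C@@H](c1ccc(O[Si](C)(C)C(C)(C)C)c(OC)c1)O2
F6 | step 23 | hexa-TBS ether of the target (all six hydroxyls silylated, dihydrobenzofuran closed) | COc1cc([C@@H](O[Si](C)(C)C(C)(C)C)[C@H](CO[Si](C)(C)C(C)(C)C)c2cc(C[C@H]3COC(=O)[C@@H]3Cc3cc(OC)c4c(c3)[C@H](CO[Si](C)(C)C(C)(C)C)[C@@H](c3ccc(O[Si](C)(C)C(C)(C)C)c(OC)c3)O4)cc(OC)c2O[Si](C)(C)C(C)(C)C)ccc1O[Si](C)(C)C(C)(C)C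
F7 | step 14 | (4R)-4-benzyl-3-(2-{2-(TBS-oxy)-3-methoxy-5-[(triethylsilyloxy)methyl]phenyl}acetyl)thiazolidine-2-thione | COc1cc(CO[Si](CC)(CC)CC)cc(CC(=O)N2C(=S)SC[C@H]2Cc2ccccc2)c1O[Si](C)(C)C(C)(C)C
F8 | step 14 | O-trimethylsilyl ether of adduct F9 | COc1cc([C@@H](O[Si](C)(C)C)[C@H](C(=O)N2C(=S)SC[C@H]2Cc2ccccc2)c2cc(CO[Si](CC)(CC)CC)cc(OC)c2O[Si](C)(C)C(C)(C)C)ccc1O[Si](C)(C)C(C)(C)C
F9 | step 14 | (4R)-4-benzyl-3-[(2R,3S)-3-hydroxy-3-[4-(TBS-oxy)-3-methoxyphenyl]-2-{2-(TBS-oxy)-3-methoxy-5-[(triethylsilyloxy)methyl]phenyl}propanoyl]thiazolidine-2-thione | COc1cc([C@@H](O)[C@H](C(=O)N2C(=S)SC[C@H]2Cc2ccccc2)c2cc(CO[Si](CC)(CC)CC)cc(OC)c2O[Si](C)(C)C(C)(C)C)ccc1O[Si](C)(C)C(C)(C)C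
F10 | step 22 | tert-butyl (1S,2R)-3-(TBS-oxy)-1-[4-(TBS-oxy)-3-methoxyphenyl]-2-{2-(TBS-oxy)-3-methoxy-5-[(triethylsilyloxy)methyl]phenyl}propyl carbonate | COc1cc(CO[Si](CC)(CC)CC)cc([C@H](CO[Si](C)(C)C(C)(C)C)[C@H](OC(=O)OC(C)(C)C)c2ccc(O[Si](C)(C)C(C)(C)C)c(OC)c2)c1O[Si](C)(C)C(C)(C)C
F11 | step 22 | ring A benzylic alcohol from F10 (TES ether removed) | COc1cc(CO)cc([C@H](CO[Si](C)(C)C(C)(C)C)[C@H](OC(=O)OC(C)(C)C)c2ccc(O[Si](C)(C)C(C)(C)C)c(OC)c2)c1O[Si](C)(C)C(C)(C)C
F12 | step 22 | ring A benzylic bromide from F11 | COc1cc(CBr)cc([C@H](CO[Si](C)(C)C(C)(C)C)[C@H](OC(=O)OC(C)(C)C)c2ccc(O[Si](C)(C)C(C)(C)C)c(OC)c2)c1O[Si](C)(C)C(C)(C)C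
F13 | step 22 | analogue of precursor 33 with a tert-butyl carbonate in place of the acetate | COc1cc([C@@H](O[Si](C)(C)C(C)(C)C)[C@H](CO[Si](C)(C)C(C)(C)C)c2cc(C[C@H]3COC(=O)[C@@H]3Cc3cc(OC)c(O[Si](C)(C)C(C)(C)C)c(c3)[C@H](CO[Si](C)(C)C(C)(C)C)[C@H](OC(=O)OC(C)(C)C)c3ccc(O[Si](C)(C)C(C)(C)C)c(OC)c3)cc(OC)c2O[Si](C)(C)C(C)(C)C)ccc1O[Si](C)(C)C(C)(C)C
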